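## Structural features

The target is an elemane-type sesquiterpene lactone: a fully substituted cyclohexane (C5–C10) cis-fused at C6/C7 to a γ-lactone (C6–O–C12(=O)–C11–C7). C10 is quaternary (methyl C14, vinyl C1=C2), C5 carries the isopropenyl group (C3=C4–C15), C8 an acetate, and C11 is a second fully substituted carbon bearing methyl C13 and a (Z)-2-methylbut-2-enoate (angelate). Six stereocentres are packed together (C10, C5, C6, C7, C8 in the carbocycle and C11 beside it). The isopropenyl group is cis to the C10 methyl and trans to the C6 oxygen. The C6–O and C7–C11 bonds are cis, the C8 acetate is trans to C11, and at C11 the acyloxy group lies on the convex face, syn to H7. Fragile elements are the Z-enoate (isomerises to the tiglate under nucleophilic or basic catalysis), the tertiary ester, the 1,3-related esters on C8 and C11 (acyl exchange through any alkoxide), and the 1,2-dialkenyl unit at C5/C10 (Cope-prone on heating). The two terminal alkenes also forbid hydrogenation, hydroboration and unselective electrophilic oxidation once they are in place. The real difficulty is the vicinal pair C10 (quaternary)/C5, followed by the C6–C7–C8 triad in which the C8 oxygen sits cis to the C10 methyl. The key step exploits the para relationship of C10 and C7 in the six-membered ring. C10, its methyl and a one-carbon precursor of the vinyl group come from an α-methyl acrolein, and C5–C8 come from a 1-amino-3-siloxydiene whose oxygen marks C7 and whose nitrogen turns C5 into the β-carbon of an enone.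

## Logic of the disconnections

32 ⇒ 30 (through 31). The acetyl C–O bond at C8 is cut and the oxygen is carried as a silyl ether. An acetate would not survive the enolate chemistry at C11, and a free C8 alkoxide could take over the C11 acyl group or the lactone. The forward step must therefore unmask C8–OH without ever forming an alkoxide and acetylate last.

30 ⇒ 28 + 29. The ester C–O bond at O11 is cut. The Z-enoate is the most fragile group, so it is attached late from a donor that already has the Z geometry. This leaves a plain tertiary α-hydroxy lactone. The forward step must acylate a hindered tertiary oxygen without Z/E isomerisation.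

28 ⇒ 26 (through 27). The C11–O bond is cut. C11 is α to the lactone carbonyl, its enolate is planar, and the cis-fused bicycle leaves open exactly the face that the oxygen has to occupy. C11 therefore needs no earlier control. The oxidant must be an electrophilic oxygen source that ignores two terminal alkenes.

26 ⇒ 24 ⇒ 23. The lactone carbonyl is taken back to a mixed acetal and the silyl ether to the alcohol. A haloacetal cyclises readily as a radical, whereas a haloester does not. The forward oxidation must touch only the acetal carbon.

23 ⇒ 21. The C7–C11 and C8–O bonds are cut together. A radical tethered through O6 can only close cis onto C7, and the new ring then shields one face of the C8 radical, so oxygen enters trans to C11. This adds across C7=C8 without any reagent that would attack the vinyl or isopropenyl groups. The cyclisation must outrun capture of the first radical by oxygen.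

21 ⇒ 19 + 20. The acetal C12–O6 bond and the C11–Br bond are cut. C11, C12 and C13 come from a three-carbon enol ether. The only demand is that the halonium forms on the enol ether and not on the other alkenes.

19 ⇒ 18. The C1=C2 bond is cut to an aldehyde. From this point on no carbonyl group is present, and before it the aldehyde had to stay masked. The methylenation must cope with a neopentyl aldehyde and a free hydroxyl.

18 ⇒ 17 ⇒ 15 ⇒ 14. The C7=C8 alkene is traced to the C7 ketone through its arylsulfonylhydrazone, and the aldehyde to its acetal. This moves functionality off C7, which must end as CH, onto the alkene needed for the radical step. The forward reaction must metalate at C8 only and keep the C6–O bond.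

14 ⇒ 12 (through 13). The C6–O bond is cut. The enol ether in 12 is regiodefined by the conjugate addition that made it. The oxidant must enter anti to the C5 substituent and prefer the enol ether over the isopropenyl alkene.

12 ⇒ 10 + 11. The C5–C4 bond is cut, since C5 is the β-carbon of the enone. The face is chosen by the adjacent quaternary centre, which requires the C1 substituent to be clearly larger than methyl; hence the acetal.

10 ⇒ 9 ⇒ 7 (through 8). The acetal returns to the aldehyde and the enone to the β-amino silyl enol ether. The forward steps must unveil the enone without harming the non-enolisable but base-sensitive formyl group, and then protect the aldehyde in preference to the conjugated ketone.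

7 ⇒ 5 + 6. The C5–C10 and C8–C9 bonds are cut. This is the only point at which absolute configuration is introduced; C10 is set and everything else is relayed from it. The nitrogen of 5 carries an acyl group rather than two alkyl groups. A dialkylamino diene would add to 6 without the catalyst and would bind the Lewis acid, so enantiofacial control could not be expected from it.

5 ⇒ 4 ⇒ 3 ⇒ 1 + 2. The Si–O, N–acyl and N–C(vinyl) bonds are cut in turn, down to a commercial enaminone and a primary amine.

## Other disconnections considered

Alternative 1: The cut runs through C6–C7 and the lactone C12–O bond. In the forward sense the open-chain aldehyde A1, which carries a 2-(bromomethyl)acrylate, would be treated with zinc or CrCl2. The allylmetal would add through C7 to the C6 aldehyde and the alkoxide would lactonise, giving A2.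
- In favour: one step would form the carbocycle, the cis ring fusion and the lactone, and the C8 oxygen would arrive with its configuration already set. On these two points the alternative is better than the chosen plan, which spends steps 12–15 on them.
- Against: A1 must already contain the vicinal C10/C5 pair in an open chain, which is the hardest part of the molecule and is not helped by the ring closure. C5 is α to the aldehyde and can epimerise. A2 would still need its exocyclic methylene converted into the oxygenated C11, a radical hydration that must distinguish a conjugated alkene from a vinyl and an isopropenyl group.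
- Comparison: the mechanism is as sound as that of the chosen plan. The chosen plan sets C10 by a catalyst and functionalises C11 through an enolate, which is chemoselective. Overall step count would be no lower once A1 is made.

Alternative 2: The cut removes C1–C10 and C4–C5 as a photocycloaddition of the enone A3 with 1-methylcyclobutene A4 to the tricycle A5. Thermal opening of the bicyclo[2.2.0]hexane unit would then give the dialkenyl ketone A6.
- In favour: two steps would deliver the quaternary carbon and both alkenyl groups. The C8 oxygen is present from the start, and the ketone ends at C6, so C7 is an α-carbon. That polarity is better than in the chosen plan, where C7 is a carbonyl carbon that has to be turned into CH.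
- Against: head-to-head versus head-to-tail regiochemistry with an unsymmetrical cyclobutene is uncertain, and face selection would rest on a remote silyloxy group. The opening needs temperatures at which Cope rearrangement of the product can compete. In A6 the C8 silyloxy group is β to the ketone and prone to elimination once C7 is enolised, and C5 is epimerisable.
- Comparison: step economy is better than in the chosen plan. Stereochemical certainty at C10/C5 is lower, and absolute configuration would depend entirely on A3 rather than on a catalyst.

Alternative 3: The cut is C9–C10. The open-chain enone A7 would be treated with TiCl4 or EtAlCl2, so that the allylsilane γ-carbon C10 adds to C9 of the vinyl ketone, closing the ring and releasing the vinyl group to give A8.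
- In favour: A8 contains C5, C6 and C10 with the vinyl group already in place, so no aldehyde protection, deprotection or methylenation is needed. Here the alternative is better than the chosen plan.
- Against: the quaternary centre would be set only by relay from C5 through two competing chair-like arrangements. The vinyl ketone and the β-alkoxy ketone are sensitive to the Lewis acid. The benzyl ether would have to be removed without hydrogenolysis. A7 needs its own stereocontrolled assembly.
- Comparison: after ring closure the problem at C7, C8 and C11 is the same as in the chosen plan (equal). The chosen plan is more secure for C10 and starts from simpler materials, and the overall length would be similar.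

Key step: step 4

Assumption: the (S,S) antipode of the salen–chromium complex is taken to deliver the diene to the face of bound methacrolein that gives the 6S aldehyde 7; if the sense of induction is the reverse, the (R,R) antipode is used with no other change.

## Route

Step 1
Reactants: 1 (E)-4-(dimethylamino)but-3-en-2-one; 2 benzylamine
Product: 3 (Z)-4-(benzylamino)but-3-en-2-one
Conditions: EtOH, reflux
Reagents that add atoms: none
Why: Amine exchange on a vinylogous amide (addition–elimination at the β-carbon), driven by loss of volatile dimethylamine; the secondary enaminone is held in the Z form by its N–H···O hydrogen bond.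

Step 2
Reactants: 3 (Z)-4-(benzylamino)but-3-en-2-one
Product: 4 methyl benzyl[(E)-3-oxobut-1-en-1-yl]carbamate
Conditions: NaN(SiMe3)2, THF, −78 °C; ClCO2Me, −78 → 0 °C
Reagents that add atoms: methyl chloroformate, COC(=O)Cl
Why: N-Acylation of the sodium salt of the vinylogous amide gives the vinylogous imide. The acyl group is what later makes the diene non-basic and unreactive toward a dienophile that is not bound to the catalyst.

Step 3
Reactants: 4 methyl benzyl[(E)-3-oxobut-1-en-1-yl]carbamate
Product: 5 methyl benzyl[(E)-3-(tert-butyldimethylsilyloxy)buta-1,3-dien-1-yl]carbamate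
Conditions: KN(SiMe3)2, THF, −78 °C; t-BuMe2SiCl
Reagents that add atoms: tert-butyldimethylsilyl chloride, CC(C)(C)[Si](C)(C)Cl
Why: Kinetic deprotonation of the methyl ketone and O-silylation of the enolate (silyl enol ether formation) give the 1-amino-3-siloxydiene with the E enamide geometry retained.

Step 4
Reactants: 5 methyl benzyl[(E)-3-(tert-butyldimethylsilyloxy)buta-1,3-dien-1-yl]carbamate; 6 methacrolein
Product: 7 methyl benzyl[(1R,6S)-6-formyl-6-methyl-3-(tert-butyldimethylsilyloxy)cyclohex-2-en-1-yl]carbamate (endo adduct)
Conditions: (S,S)-[Cr(salen)]SbF6 (5 mol %; salen = N,N′-bis(3,5-di-tert-butylsalicylidene)cyclohexane-1,2-diaminate, trivalent chromium), 4 Å MS, CH2Cl2, −40 °C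
Reagents that add atoms: none
Why: The cationic chromium centre binds the aldehyde oxygen of 6 and lowers its LUMO, and the electron-rich diene adds in a concerted but strongly asynchronous normal-demand Diels–Alder reaction; the closest known type is the salen–metal-catalysed cycloaddition of carbamate-substituted 1-amino-3-siloxydienes with α-substituted acroleins. The six-membered ring closes by [4+2] cycloaddition: the siloxy-activated terminus C8 bonds to the unsubstituted carbon C9, and the nitrogen-bearing terminus C5 bonds to the fully substituted C10. Regiochemistry follows from the largest coefficients (C8 of the diene, C9 of the dienophile) and is reinforced by both donor groups. C10 is set by the chiral complex, which exposes one enantioface of the metal-bound aldehyde; C5 is set relative to C10 by the endo placement of the formyl group and is discarded in step 5. The selectivity that matters is therefore enantiofacial, and it depends on suppressing the uncatalysed pathway: the acylated nitrogen makes 5 inert toward free 6 at −40 °C and non-basic toward the metal, which a dialkylamino diene would not be. Molecular sieves keep the cationic complex dry and the silyl enol ether intact.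

Step 5
Reactants: 7 endo adduct
Product: 9 (1S)-1-methyl-4-oxocyclohex-2-ene-1-carbaldehyde, via keto carbamate 8 (not isolated)
Conditions: 1 M HCl, THF, 0 °C; then DBU, CH2Cl2, rt
Reagents that add atoms: none
Why: Acid hydrolysis of the silyl enol ether unmasks the β-carbamato ketone, and base-induced E1cB loss of the carbamate (retro-aza-Michael) gives the enone. C5 is destroyed, and C10, which has no acidic hydrogen, is untouched.

Step 6
Reactants: 9 (1S)-1-methyl-4-oxocyclohex-2-ene-1-carbaldehyde
Product: 10 (4S)-4-(1,3-dioxolan-2-yl)-4-methylcyclohex-2-en-1-one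
Conditions: Me3SiOCH2CH2OSiMe3, Me3SiOTf (5 mol %), CH2Cl2, −78 → −20 °C; pyridine
Reagents that add atoms: 1,2-bis(trimethylsilyloxy)ethane, C[Si](C)(C)OCCO[Si](C)(C)C
Why: Silyl-triflate-catalysed acetalisation with the bis-silyl glycol takes the aldehyde and leaves the conjugated ketone. The dioxolane shields the aldehyde from the organometallic reagent and makes the C1 substituent clearly larger than the C14 methyl.

Step 7
Reactants: 10 (4S)-4-(1,3-dioxolan-2-yl)-4-methylcyclohex-2-en-1-one; 11 isopropenylmagnesium bromide
Product: 12 {[(3R,4S)-4-(1,3-dioxolan-2-yl)-4-methyl-3-(prop-1-en-2-yl)cyclohex-1-en-1-yl]oxy}trimethylsilane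
Conditions: CuBr·SMe2 (10 mol %), Me3SiCl, THF, −78 °C; Et3N
Reagents that add atoms: chlorotrimethylsilane, C[Si](C)(C)Cl
Why: Copper-catalysed, chlorosilane-accelerated conjugate addition of the alkenyl Grignard reagent. Attack at C5 goes through the half-chair that keeps the incoming group anti to the bulkier dioxolanyl substituent on the neighbouring quaternary carbon, so isopropenyl ends cis to the methyl. The enolate is trapped regiospecifically as the C6=C7 silyl enol ether.

Step 8
Reactants: 12 silyl enol ether
Product: 14 (2S,3R,4S)-4-(1,3-dioxolan-2-yl)-2-hydroxy-4-methyl-3-(prop-1-en-2-yl)cyclohexan-1-one, via silyloxy epoxide 13 (not isolated)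
Conditions: dimethyldioxirane, acetone/CH2Cl2, −78 → −40 °C; then AcOH, THF/H2O, rt
Reagents that add atoms: dimethyldioxirane, CC1(C)OO1
Why: Rubottom oxidation: the electron-rich silyl enol ether is epoxidised far faster than the 1,1-disubstituted alkene, and from the face anti to the C5 isopropenyl group. C6–OH is therefore trans to it, which is also the more stable diequatorial arrangement.

Step 9
Reactants: 14 α-hydroxy ketone
Product: 15 2,4,6-triisopropylbenzenesulfonylhydrazone of 14
Conditions: 2,4,6-(i-Pr)3C6H2SO2NHNH2, 4 Å MS, THF, rt
Reagents that add atoms: 2,4,6-triisopropylbenzenesulfonohydrazide, CC(C)c1cc(C(C)C)c(S(=O)(=O)NN)c(C(C)C)c1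
Why: Condensation of the ketone with the arylsulfonyl hydrazide. The sulfonamide nitrogen is expected to settle anti to the more substituted C6 and so syn to the C8 methylene, which fixes the site of metalation in the next step.

Step 10
Reactants: 15 hydrazone
Product: 18 (1S,5R,6R)-5-hydroxy-1-methyl-6-(prop-1-en-2-yl)cyclohex-3-ene-1-carbaldehyde, via dilithio alkoxide 16 (not isolated), via dioxolane allylic alcohol 17 (not isolated)
Conditions: n-BuLi (3.5 equiv), THF, −78 → 0 °C; H2O; then 1 M HCl, THF, rt
Reagents that add atoms: water, O
Why: Shapiro reaction: the species deprotonated at oxygen, nitrogen and C8 loses sulfinate and dinitrogen to give the C7 alkenyllithium, which is protonated. An alkoxide on C6 cannot be expelled, so the allylic C–O bond and its configuration persist. Dilute acid then releases the aldehyde from the dioxolane.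

Step 11
Reactants: 18 hydroxy aldehyde
Product: 19 (1R,5R,6R)-5-ethenyl-5-methyl-6-(prop-1-en-2-yl)cyclohex-2-en-1-ol
Conditions: Ph3PCH3Br, KOt-Bu, THF, 0 °C → rt
Reagents that add atoms: methyltriphenylphosphonium bromide, C[P+](c1ccccc1)(c1ccccc1)c1ccccc1.[Br-]
Why: Wittig methylenation of the non-enolisable neopentyl aldehyde. The free hydroxyl only consumes an extra equivalent of ylide, and no stereocentre is touched.

Step 12
Reactants: 19 dienol; 20 1-ethoxyprop-1-ene
Product: 21 2-bromo-1-ethoxypropyl ether of 19 (mixed bromoacetal)
Conditions: N-bromosuccinimide, CH2Cl2, −40 → 0 °C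
Reagents that add atoms: N-bromosuccinimide, O=C1CCC(=O)N1Br
Why: Haloetherification: the bromonium ion forms on the most electron-rich alkene, the enol ether, and is captured by the allylic alcohol. This gives the mixed bromoacetal of the Ueno–Stork method; its two new centres do not matter because C12 is later oxidised and C11 is re-set.

Step 13
Reactants: 21 bromoacetal
Product: 23 2-ethoxy-6-ethenyl-3,6-dimethyl-7-(prop-1-en-2-yl)octahydro-1-benzofuran-4-ol, via hydroperoxide 22 (not isolated)
Conditions: n-Bu3SnH (slow addition), dry air, toluene, 0 °C → rt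
Reagents that add atoms: dioxygen, O=O
Why: Oxygenative Ueno–Stork cyclisation: the C11 radical closes 5-exo onto C7 from the face of the C6 oxygen, and cis ring fusion is the only geometrically possible outcome. The C8 radical is captured by dioxygen anti to the new C7–C11 bond, on the convex face, giving C8–O trans to C11. The stannane reduces the hydroperoxide to the alcohol.

Step 14
Reactants: 23 bicyclic lactol ether alcohol
Product: 24 tert-butyldimethylsilyl ether of 23
Conditions: t-BuMe2SiCl, imidazole, DMAP (cat.), DMF, 40 °C
Reagents that add atoms: tert-butyldimethylsilyl chloride, CC(C)(C)[Si](C)(C)Cl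
Why: Standard silylation of the secondary alcohol. A silyl ether tolerates the chromic acid step and the strongly basic enolate chemistry, which an acetate would not.

Step 15
Reactants: 24 silyl ether
Product: 26 4-(tert-butyldimethylsilyloxy)-6-ethenyl-3,6-dimethyl-7-(prop-1-en-2-yl)hexahydro-1-benzofuran-2(3H)-one, via lactol 25 (not isolated)
Conditions: CrO3, H2SO4, H2O, acetone, 0 °C
Reagents that add atoms: water, O
Why: Jones oxidation of a 2-alkoxytetrahydrofuran: acid opens the mixed acetal to the lactol, which is oxidised to the γ-lactone. Isolated alkenes and the secondary silyl ether are expected to be inert under brief treatment at 0 °C.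

Step 16
Reactants: 26 lactone
Product: 28 3-hydroxy derivative of 26 (hydroxyl syn to H3a), via potassium enolate 27 (not isolated)
Conditions: KN(SiMe3)2, THF, −78 °C; 2-(phenylsulfonyl)-3-phenyloxaziridine; NH4Cl
Reagents that add atoms: 2-(phenylsulfonyl)-3-phenyloxaziridine, O=S(=O)(c1ccccc1)N1OC1c1ccccc1
Why: α-Hydroxylation of a lactone enolate with an N-sulfonyloxaziridine; deprotonation erases the mixture at C11. The oxidant approaches the planar enolate on the convex face, syn to H7 and away from the carbocycle, so the hydroxyl ends on the exo face and the methyl on the endo face, as the target requires.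

Step 17
Reactants: 28 α-hydroxy lactone; 29 angelic anhydride
Product: 30 (Z)-2-methylbut-2-enoate of 28
Conditions: LiN(SiMe3)2, THF, −78 °C; then 29, −78 → 0 °C
Reagents that add atoms: none
Why: Acylation of the lithium tertiary alkoxide by the symmetrical anhydride at low temperature. No nucleophilic amine catalyst is present, and it is such catalysts that isomerise Z-enoates by conjugate addition–elimination.

Step 18
Reactants: 30 silyl ether angelate
Product: 32 (3S,3aR,4S,6R,7R,7aS)-4-(acetyloxy)-6-ethenyl-3,6-dimethyl-2-oxo-7-(prop-1-en-2-yl)octahydro-1-benzofuran-3-yl (2Z)-2-methylbut-2-enoate, via C8 alcohol 31 (not isolated)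
Conditions: HF·pyridine, pyridine/THF, 0 °C → rt; NaHCO3 work-up; then Ac2O, DMAP (cat.), pyridine, rt
Reagents that add atoms: acetic anhydride, CC(=O)OC(C)=O
Why: Cleavage of the silyl ether by acidic fluoride never generates an alkoxide, so acyl migration from O11 and translactonisation are avoided. The liberated secondary alcohol is then acetylated under standard nucleophilic catalysis.

## Compound list

1 | (E)-4-(dimethylamino)but-3-en-2-one | CN(C)/C=C/C(C)=O | starting material
2 | benzylamine | NCc1ccccc1 | starting material
3 | (Z)-4-(benzylamino)but-3-en-2-one | CC(=O)/C=C\NCc1ccccc1 | intermediate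
4 | methyl benzyl[(E)-3-oxobut-1-en-1-yl]carbamate | COC(=O)N(Cc1ccccc1)/C=C/C(C)=O | intermediate
5 | methyl benzyl[(E)-3-(tert-butyldimethylsilyloxy)buta-1,3-dien-1-yl]carbamate | COC(=O)N(Cc1ccccc1)/C=C/C(=C)O[Si](C)(C)C(C)(C)C | intermediate
6 | methacrolein (2-methylprop-2-enal) | CC(=C)C=O | starting material
7 | methyl benzyl[(1R,6S)-6-formyl-6-methyl-3-(tert-butyldimethylsilyloxy)cyclohex-2-en-1-yl]carbamate (formyl cis to nitrogen) | O=C[C@@]1(C)CCC(O[Si](C)(C)C(C)(C)C)=C[C@H]1N(Cc2ccccc2)C(=O)OC | intermediate
8 | methyl benzyl[(1R,2S)-2-formyl-2-methyl-5-oxocyclohexyl]carbamate | O=C[C@@]1(C)CCC(=O)C[C@H]1N(Cc2ccccc2)C(=O)OC | intermediate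
9 | (1S)-1-methyl-4-oxocyclohex-2-ene-1-carbaldehyde | O=C[C@@]1(C)CCC(=O)C=C1 | intermediate
10 | (4S)-4-(1,3-dioxolan-2-yl)-4-methylcyclohex-2-en-1-one | C1(OCCO1)[C@@]2(C)CCC(=O)C=C2 | intermediate
11 | isopropenylmagnesium bromide | CC(=C)[Mg]Br | starting material
12 | {[(3R,4S)-4-(1,3-dioxolan-2-yl)-4-methyl-3-(prop-1-en-2-yl)cyclohex-1-en-1-yl]oxy}trimethylsilane | C1(OCCO1)[C@@]2(C)CCC(O[Si](C)(C)C)=C[C@@H]2C(=C)C | intermediate
13 | 1,2-epoxide of 12 (epoxide oxygen trans to isopropenyl, trimethylsilyloxy on the epoxide carbon) | C1(OCCO1)[C@@]2(C)CC[C@@]3(O[Si](C)(C)C)O[C@H]3[C@@H]2C(=C)C | intermediate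
14 | (2S,3R,4S)-4-(1,3-dioxolan-2-yl)-2-hydroxy-4-methyl-3-(prop-1-en-2-yl)cyclohexan-1-one | C1(OCCO1)[C@@]2(C)CCC(=O)[C@@H](O)[C@@H]2C(=C)C | intermediate
15 | 2,4,6-triisopropylbenzenesulfonylhydrazone of 14 (N–N bond syn to the C8 methylene) | C1(OCCO1)[C@@]2(C)CC/C(=N\NS(=O)(=O)c3c(C(C)C)cc(C(C)C)cc3C(C)C)[C@@H](O)[C@@H]2C(=C)C | intermediate
16 | lithium alkoxide of 17 lithiated at the alkene carbon next to the carbinol (C7) | C1(OCCO1)[C@@]2(C)CC=C([Li])[C@@H](O[Li])[C@@H]2C(=C)C | intermediate
17 | (1R,5S,6R)-5-(1,3-dioxolan-2-yl)-5-methyl-6-(prop-1-en-2-yl)cyclohex-2-en-1-ol | C1(OCCO1)[C@@]2(C)CC=C[C@@H](O)[C@@H]2C(=C)C | intermediate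
18 | (1S,5R,6R)-5-hydroxy-1-methyl-6-(prop-1-en-2-yl)cyclohex-3-ene-1-carbaldehyde | O=C[C@@]1(C)CC=C[C@@H](O)[C@@H]1C(=C)C | intermediate
19 | (1R,5R,6R)-5-ethenyl-5-methyl-6-(prop-1-en-2-yl)cyclohex-2-en-1-ol | C=C[C@@]1(C)CC=C[C@@H](O)[C@@H]1C(=C)C | intermediate
20 | 1-ethoxyprop-1-ene (E/Z mixture) | CCOC=CC | starting material
21 | 2-bromo-1-ethoxypropyl ether of 19 (epimers at both side-chain carbons) | C=C[C@@]1(C)CC=C[C@@H](OC(OCC)C(C)Br)[C@@H]1C(=C)C | intermediate
22 | 2-ethoxy-6-ethenyl-4-hydroperoxy-3,6-dimethyl-7-(prop-1-en-2-yl)octahydro-1-benzofuran (ring carbons configured as in 32; epimers at C2 and C3) | C=C[C@@]1(C)C[C@H](OO)[C@@H]2[C@@H](OC(OCC)C2C)[C@@H]1C(=C)C | intermediate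
23 | 2-ethoxy-6-ethenyl-3,6-dimethyl-7-(prop-1-en-2-yl)octahydro-1-benzofuran-4-ol (cis ring fusion, 4-OH trans to C3, C3a, C4, C6, C7, C7a configured as in 32; epimers at C2 and C3) | C=C[C@@]1(C)C[C@H](O)[C@@H]2[C@@H](OC(OCC)C2C)[C@@H]1C(=C)C | intermediate
24 | tert-butyldimethylsilyl ether of 23 | C=C[C@@]1(C)C[C@H](O[Si](C)(C)C(C)(C)C)[C@@H]2[C@@H](OC(OCC)C2C)[C@@H]1C(=C)C | intermediate
25 | lactol from 24 (2-hydroxy in place of 2-ethoxy) | C=C[C@@]1(C)C[C@H](O[Si](C)(C)C(C)(C)C)[C@@H]2[C@@H](OC(O)C2C)[C@@H]1C(=C)C | intermediate
26 | 4-(tert-butyldimethylsilyloxy)-6-ethenyl-3,6-dimethyl-7-(prop-1-en-2-yl)hexahydro-1-benzofuran-2(3H)-one (ring carbons as in 32; epimers at C3) | C=C[C@@]1(C)C[C@H](O[Si](C)(C)C(C)(C)C)[C@@H]2[C@@H](OC(=O)C2C)[C@@H]1C(=C)C | intermediate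
27 | potassium enolate of 26 | C=C[C@@]1(C)C[C@H](O[Si](C)(C)C(C)(C)C)[C@@H]2[C@@H](OC(O[K])=C2C)[C@@H]1C(=C)C | intermediate
28 | 4-(tert-butyldimethylsilyloxy)-6-ethenyl-3-hydroxy-3,6-dimethyl-7-(prop-1-en-2-yl)hexahydro-1-benzofuran-2(3H)-one (3-OH syn to H3a; all centres as in 32) | C=C[C@@]1(C)C[C@H](O[Si](C)(C)C(C)(C)C)[C@@H]2[C@@H](OC(=O)[C@@]2(C)O)[C@@H]1C(=C)C | intermediate
29 | angelic anhydride, (Z)-2-methylbut-2-enoic anhydride (commercial, otherwise made from angelic acid) | C/C=C(/C)C(=O)OC(=O)/C(C)=C\C | starting material
30 | (2Z)-2-methylbut-2-enoate of 28 | C=C[C@@]1(C)C[C@H](O[Si](C)(C)C(C)(C)C)[C@@H]2[C@@H](OC(=O)[C@@]2(C)OC(=O)/C(C)=C\C)[C@@H]1C(=C)C | intermediate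
31 | 4-hydroxy compound from 30 (silyl group removed) | C=C[C@@]1(C)C[C@H](O)[C@@H]2[C@@H](OC(=O)[C@@]2(C)OC(=O)/C(C)=C\C)[C@@H]1C(=C)C | intermediate
32 | (3S,3aR,4S,6R,7R,7aS)-4-(acetyloxy)-6-ethenyl-3,6-dimethyl-2-oxo-7-(prop-1-en-2-yl)octahydro-1-benzofuran-3-yl (2Z)-2-methylbut-2-enoate | C=C[C@@]1(C)C[C@H](OC(C)=O)[C@@H]2[C@@H](OC(=O)[C@@]2(C)OC(=O)/C(C)=C\C)[C@@H]1C(=C)C | target

## Step count and least certain steps

Total: 18 steps. Longest linear sequence: 18 steps (the route is linear from 1 to 32, with 14 steps after the key step).

Step 4 (key step). The most likely failure is loss of enantiofacial control. Any cycloaddition that takes place off the metal gives racemic material, whether it is the thermal background reaction or one promoted by silyl cations formed once traces of water have hydrolysed the diene. The cationic complex can also be slowed by binding of the product. The fallback replaces catalyst control by auxiliary control while forming the same two bonds. Starting from 1, amine exchange with trans-2,5-diphenylpyrrolidine, used as whichever enantiomer leads to the 1S aldehyde, gives (E)-4-(trans-2,5-diphenylpyrrolidin-1-yl)but-3-en-2-one F1. Its potassium enolate is silylated to trans-1-[(E)-3-(tert-butyldimethylsilyloxy)buta-1,3-dien-1-yl]-2,5-diphenylpyrrolidine F2. Thermal cycloaddition with 6 in toluene gives the amino aldehyde (1S,2R)-2-(trans-2,5-diphenylpyrrolidin-1-yl)-1-methyl-4-(tert-butyldimethylsilyloxy)cyclohex-3-ene-1-carbaldehyde F3 under control of the C2-symmetric amine. Dilute HCl in THF then hydrolyses the enol ether and expels the protonated auxiliary, so the route is rejoined at 9.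

Step 5. The carbamate is a poor leaving group, so β-elimination may be incomplete, and the vinylogous formyl ketone may be degraded by attack at the aldehyde if stronger base is needed. Fallback from 7: LiAlH4 in Et2O reduces the aldehyde to the primary alcohol and the carbamate to the N-methyl amine, giving {(1S,2R)-2-[benzyl(methyl)amino]-1-methyl-4-(tert-butyldimethylsilyloxy)cyclohex-3-en-1-yl}methanol F4. Aqueous HF in MeCN cleaves the enol ether and eliminates the now basic amine as its ammonium ion to give (4S)-4-(hydroxymethyl)-4-methylcyclohex-2-en-1-one F5. Dess–Martin oxidation returns the route to 9.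

Step 10. Metalation may occur at the wrong site, or the alkyllithium may add to C=N, if the hydrazone adopts the geometry in which N–H is hydrogen-bonded to the C6 hydroxyl. The allylic alcohol may also ionise during the acid treatment. Fallback from 14: silylation (t-BuMe2SiOTf, 2,6-lutidine) gives the silyl ether of 14 F6. KN(SiMe3)2 and PhNTf2 convert it into the C7 enol triflate F7 by kinetic deprotonation at the C8 methylene. Pd(OAc)2/PPh3 with HCO2H and n-Bu3N reduces the triflate to the silyl ether of 17 F8. Aqueous HCl in THF then removes the silyl ether and the dioxolane together, and the route is rejoined at 18.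

Step 13. The C11 radical may be captured by oxygen before it has cyclised, the C8 radical may simply be reduced, or face discrimination at C8 may be eroded by the C10 methyl on the same side. The fallback separates ring closure from oxygenation. From 19, N-iodosuccinimide and 20 give the 1-ethoxy-2-iodopropyl ether of 19 F9. Et3B with a trace of air, in the absence of any reductant, effects iodine-atom-transfer cyclisation to 2-ethoxy-6-ethenyl-4-iodo-3,6-dimethyl-7-(prop-1-en-2-yl)octahydro-1-benzofuran F10. This cyclised iodide is then treated with n-Bu3SnH under air, so that only the C8 radical ever meets oxygen, and 23 is reached.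

Step 17. Acylation of the congested tertiary alkoxide may be slow, and the Z acyl group may isomerise to the E isomer if the reaction has to be forced. Fallback from 28: the lithium alkoxide is acylated with the small, highly electrophilic 2-[bis(2,2,2-trifluoroethoxy)phosphoryl]propanoyl chloride to give the 2-[bis(2,2,2-trifluoroethoxy)phosphoryl]propanoate of 28 F11. A Still–Gennari olefination with acetaldehyde (KN(SiMe3)2, 18-crown-6, THF, −78 °C) then builds the Z-enoate on the oxygen, and the route is rejoined at 30.

## Further compounds

F1 | step 4 | (E)-4-(trans-2,5-diphenylpyrrolidin-1-yl)but-3-en-2-one (one enantiomer; the structures of F1–F3 do not show the hand of the pyrrolidine) | CC(=O)/C=C/N1C(c2ccccc2)CCC1c3ccccc3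
F2 | step 4 | trans-1-[(E)-3-(tert-butyldimethylsilyloxy)buta-1,3-dien-1-yl]-2,5-diphenylpyrrolidine | C=C(O[Si](C)(C)C(C)(C)C)/C=C/N1C(c2ccccc2)CCC1c3ccccc3
F3 | step 4 | (1S,2R)-2-(trans-2,5-diphenylpyrrolidin-1-yl)-1-methyl-4-(tert-butyldimethylsilyloxy)cyclohex-3-ene-1-carbaldehyde | O=C[C@@]1(C)CCC(O[Si](C)(C)C(C)(C)C)=C[C@H]1N2C(c3ccccc3)CCC2c4ccccc4
F4 | step 5 | {(1S,2R)-2-[benzyl(methyl)amino]-1-methyl-4-(tert-butyldimethylsilyloxy)cyclohex-3-en-1-yl}methanol | OC[C@@]1(C)CCC(O[Si](C)(C)C(C)(C)C)=C[C@H]1N(C)Cc2ccccc2
F5 | step 5 | (4S)-4-(hydroxymethyl)-4-methylcyclohex-2-en-1-one | OC[C@@]1(C)CCC(=O)C=C1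
F6 | step 10 | tert-butyldimethylsilyl ether of 14 | C1(OCCO1)[C@@]2(C)CCC(=O)[C@@H](O[Si](C)(C)C(C)(C)C)[C@@H]2C(=C)C
F7 | step 10 | enol trifluoromethanesulfonate of F6 (C7=C8) | C1(OCCO1)[C@@]2(C)CC=C(OS(=O)(=O)C(F)(F)F)[C@@H](O[Si](C)(C)C(C)(C)C)[C@@H]2C(=C)C
F8 | step 10 | tert-butyldimethylsilyl ether of 17 | C1(OCCO1)[C@@]2(C)CC=C[C@@H](O[Si](C)(C)C(C)(C)C)[C@@H]2C(=C)C
F9 | step 13 | 1-ethoxy-2-iodopropyl ether of 19 | C=C[C@@]1(C)CC=C[C@@H](OC(OCC)C(C)I)[C@@H]1C(=C)C
F10 | step 13 | 2-ethoxy-6-ethenyl-4-iodo-3,6-dimethyl-7-(prop-1-en-2-yl)octahydro-1-benzofuran | C=C[C@@]1(C)C[C@H](I)[C@@H]2[C@@H](OC(OCC)C2C)[C@@H]1C(=C)C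
F11 | step 17 | 2-[bis(2,2,2-trifluoroethoxy)phosphoryl]propanoate of 28 | C=C[C@@]1(C)C[C@H](O[Si](C)(C)C(C)(C)C)[C@@H]2[C@@H](OC(=O)[C@@]2(C)OC(=O)C(C)P(=O)(OCC(F)(F)F)OCC(F)(F)F)[C@@H]1C(=C)C
A1 | alternative 1 | methyl (2Z)-2-(bromomethyl)-4-(tert-butyldimethylsilyloxy)-6-ethenyl-6-methyl-8-oxo-7-(prop-1-en-2-yl)oct-2-enoate (C4, C6, C7 configured as in A2) | C=C[C@@](C)(C[C@H](O[Si](C)(C)C(C)(C)C)/C=C(\CBr)C(=O)OC)[C@H](C=O)C(=C)C
A2 | alternative 1 | 4-(tert-butyldimethylsilyloxy)-6-ethenyl-6-methyl-3-methylidene-7-(prop-1-en-2-yl)hexahydro-1-benzofuran-2(3H)-one (cis-fused, ring carbons as in 32) | C=C[C@@]1(C)C[C@H](O[Si](C)(C)C(C)(C)C)[C@@H]2[C@@H](OC(=O)C2=C)[C@@H]1C(=C)C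
A3 | alternative 2 | (5S)-5-(tert-butyldimethylsilyloxy)-3-methylcyclohex-2-en-1-one | O=C1C[C@@H](O[Si](C)(C)C(C)(C)C)CC(C)=C1
A4 | alternative 2 | 1-methylcyclobutene | CC1=CCC1
A5 | alternative 2 | cis-anti-cis 6-4-4 tricyclic photoadduct of A3 and A4 | O=C1C[C@@H](O[Si](C)(C)C(C)(C)C)C[C@]2(C)[C@H]3CC[C@@]3(C)[C@H]12
A6 | alternative 2 | 5-(tert-butyldimethylsilyloxy)-3-ethenyl-3-methyl-2-(prop-1-en-2-yl)cyclohexan-1-one (centres as at C5, C8, C10 of 32) | C=C[C@@]1(C)C[C@H](O[Si](C)(C)C(C)(C)C)CC(=O)[C@@H]1C(=C)C
A7 | alternative 3 | (6E)-4-(benzyloxy)-6-methyl-5-(prop-1-en-2-yl)-8-(trimethylsilyl)octa-1,6-dien-3-one (C4, C5 configured as in A8) | C=CC(=O)[C@@H](OCc1ccccc1)[C@H](C(=C)C)/C(C)=C/C[Si](C)(C)C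
A8 | alternative 3 | 2-(benzyloxy)-4-ethenyl-4-methyl-3-(prop-1-en-2-yl)cyclohexan-1-one | C=C[C@@]1(C)CCC(=O)[C@@H](OCc2ccccc2)[C@@H]1C(=C)C
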